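The cyclohexane core is cut across C1–C2 and C5–C6, which traces the contiguous C1/C2/C6 triad (C1 carrying C7, the cis C2 methyl, the trans C6 oxygen) back to an (E)-configured 1-methyl diene terminus and an (E)-β-acyloxy acrylate. A single copper–bis(oxazoline)-catalysed endo Diels–Alder reaction between (E)-3-methylpenta-1,3-diene and 3-[(E)-3-acetoxyacryloyl]oxazolidin-2-one closes the six-membered ring and sets these three stereocentres in absolute terms. The residual C3=C4 alkene and C5 methylene then carry the three remaining oxygens and the C5 methyl, and the pyrone–tetraene arm is grown from C7 by two Wittig homologations and an aldol condensation with the lithiated ethylpyrone.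

Key step: step 3

Convention: ring atoms keep the target numbering in every intermediate (C1 bears C7, C2 is CHMe, C3 and C5 are the methyl carbinols, C4 and C6 are CH–O); α is the face of the C2 methyl group and β the face of the C6 oxygen; chain carbons are C7–C12 counted from the ring; TBS = tert-butyldimethylsilyl.
Assumption: the (S,S)-configured copper catalyst is taken to expose the Cα re face of the β-acetoxy imide, as it does for simpler acrylimides.

Step 1
Reactants: 1 propiolic acid
Product: 2 (E)-3-acetoxyacrylic acid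
Conditions: AcOH (solvent), N-methylmorpholine (cat.), 25 → 50 °C
Reagents that add atoms: acetic acid CC(=O)O
Why: Amine-catalysed conjugate addition of acetic acid to the ynoic acid (addition–elimination through a β-ammonium acrylate) should deliver the thermodynamically preferred E enol ester.

Step 2
Reactants: 2 (E)-3-acetoxyacrylic acid; 3 oxazolidin-2-one
Product: 5 3-[(E)-3-acetoxyacryloyl]oxazolidin-2-one, via (E)-3-acetoxyacryloyl chloride 4 (not isolated)
Conditions: (COCl)2, DMF (cat.), CH2Cl2, 0 → 25 °C; evaporate; then 3, LiCl, Et3N, THF, 0 → 25 °C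
Reagents that add atoms: none
Why: Acid chloride formation followed by N-acylation of the oxazolidinone under LiCl/Et3N activation is a standard imide synthesis in which the acyl chloride outcompetes the enol ester as acyl donor.

Step 3
Reactants: 5 3-[(E)-3-acetoxyacryloyl]oxazolidin-2-one; 6 (E)-3-methylpenta-1,3-diene
Product: 7 3-[(1R,2S,6R)-6-acetoxy-2,3-dimethylcyclohex-3-ene-1-carbonyl]oxazolidin-2-one
Conditions: [Cu((S,S)-t-Bu-box)](SbF6)2 (10 mol %; t-Bu-box = 2,2'-(propane-2,2-diyl)bis(4-tert-butyl-4,5-dihydrooxazole)), 6 (4 equiv; any Z isomer present is inert), CH2Cl2, 25 °C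
Reagents that add atoms: none
Why: The imide chelates the divalent copper centre through both carbonyl oxygens, which fixes the s-cis enoyl conformation in a square-planar complex and lowers the LUMO so that a concerted, asynchronous, suprafacial [4+2] cycloaddition (the known bis(oxazoline)–copper Diels–Alder reaction of β-substituted acrylimides) can run at ambient temperature. The cyclohexene ring closes in one event by bonding the acyl-bearing carbon to the methyl-bearing diene terminus (C1–C2) and the acetoxy-bearing carbon to the CH2 terminus (C5–C6). C1 is set by the ligand, one tert-butyl group screening the Cα si face so that the diene adds to the re face and C1 becomes R. C2 follows from the endo transition state, in which the chelated acyl group lies under the diene and ends cis to the outward (E)-methyl group, and C6 follows from the retained E geometry of the dienophile, which places the acetoxy group trans to the acyl group. The step needs regio-, endo and enantioface selectivity: regiochemistry should rest on the terminal methyl group outweighing the internal one and on the more advanced bond forming at the unhindered CH2 terminus, endo selectivity on secondary overlap with the chelated carbonyl, and face selectivity on the ligand.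

Step 4
Reactants: 7 3-[(1R,2S,6R)-6-acetoxy-2,3-dimethylcyclohex-3-ene-1-carbonyl]oxazolidin-2-one
Product: 8 (1R,5S,6S)-6-(hydroxymethyl)-4,5-dimethylcyclohex-3-en-1-ol
Conditions: LiBH4 (4 equiv), MeOH (4 equiv), THF, 0 → 25 °C
Reagents that add atoms: none
Why: Reductive cleavage of the N-acyloxazolidinone with LiBH4 gives the primary alcohol and the same hydride removes the acetate, so both oxygens are freed without touching C1, C2 or C6.

Step 5
Reactants: 8 (1R,5S,6S)-6-(hydroxymethyl)-4,5-dimethylcyclohex-3-en-1-ol
Product: 9 bis-TBS ether of 8 (C7–OTBS and 6β-OTBS)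
Conditions: TBSCl (2.5 equiv), imidazole, DMF, 25 °C
Reagents that add atoms: tert-butyldimethylsilyl chloride CC(C)(C)[Si](C)(C)Cl
Why: Standard silylation with TBSCl and imidazole protects the primary and the secondary alcohol in one operation.

Step 6
Reactants: 9 bis-TBS ether
Product: 10 C5 enone (ketone at C5 conjugated with C3=C4; 1α-CH2OTBS; 2α-Me; 6β-OTBS)
Conditions: CrO3, 3,5-dimethylpyrazole, CH2Cl2, −20 °C
Reagents that add atoms: chromium trioxide O=[Cr](=O)=O
Why: Allylic oxidation with the CrO3–3,5-dimethylpyrazole complex should convert the C5 methylene, whose pseudoaxial C–H bond overlaps with the alkene, into the β-methyl enone, whereas the tertiary C2–H bond is pseudoequatorial and poorly aligned.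

Step 7
Reactants: 10 C5 enone
Product: 11 3β,4β-dihydroxy ketone (cis-diol at C3/C4; 3α-Me)
Conditions: OsO4 (5 mol %), NMO, acetone/H2O, 25 °C
Reagents that add atoms: osmium tetroxide O=[Os](=O)(=O)=O; N-methylmorpholine N-oxide C[N+]1([O-])CCOCC1; water O
Why: Catalytic OsO4 dihydroxylation (syn addition) of the enone alkene should occur on the β face, anti to the pseudoaxial C2 methyl group next to C3, which sets C3 and C4 together.

Step 8
Reactants: 11 3β,4β-dihydroxy ketone
Product: 12 C3/C4 acetonide of 11
Conditions: 2-methoxypropene, PPTS (cat.), CH2Cl2, 0 → 25 °C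
Reagents that add atoms: 2-methoxypropene C=C(C)OC
Why: Acid-catalysed ketalisation engages the cis C3/C4 diol as a dioxolane and shields the α-ketol from retro-aldol and enolisation chemistry.

Step 9
Reactants: 12 acetonide ketone
Product: 13 C5 tertiary alcohol (5α-Me and 5β-OH)
Conditions: MeLi, CeCl3, THF, −78 °C
Reagents that add atoms: methyllithium [Li]C
Why: 1,2-Addition of the weakly basic organocerium reagent to the ketone should come from the α face (equatorial attack), because the axial C3 oxygen of the cis-fused acetonide blocks the β face, which sets C5 with its hydroxyl cis to the C4 and C6 oxygens.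

Step 10
Reactants: 13 C5 tertiary alcohol
Product: 14 C7 primary alcohol (6β-OTBS retained)
Conditions: HF·pyridine, pyridine, THF, 0 °C
Reagents that add atoms: none
Why: Buffered HF·pyridine should cleave the primary silyl ether much faster than the hindered secondary one at C6 (selective desilylation).

Step 11
Reactants: 14 C7 primary alcohol
Product: 15 C7 aldehyde
Conditions: Dess–Martin periodinane, NaHCO3, CH2Cl2, 0 → 25 °C
Reagents that add atoms: none
Why: Dess–Martin oxidation gives the aldehyde under near-neutral conditions that leave the tertiary alcohol, the acetonide and the equatorial, thermodynamically preferred C1 configuration untouched.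

Step 12
Reactants: 15 C7 aldehyde
Product: 16 (E)-enal (C7=C8 with methyl on C8; C9 aldehyde)
Conditions: Ph3P=C(Me)CHO (3 equiv), toluene, 100 °C
Reagents that add atoms: 2-(triphenylphosphoranylidene)propanal CC(C=O)=P(c1ccccc1)(c1ccccc1)c1ccccc1
Why: Wittig olefination with the stabilised ylide should give the E-trisubstituted enal without added base.

Step 13
Reactants: 16 (E)-enal
Product: 17 (E,E)-dienal (C7=C8–C9=C10; C11 aldehyde)
Conditions: Ph3P=CHCHO (1.3 equiv), toluene, 80 °C, dark
Reagents that add atoms: (triphenylphosphoranylidene)acetaldehyde O=CC=P(c1ccccc1)(c1ccccc1)c1ccccc1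
Why: A second Wittig olefination with the formyl-stabilised ylide extends the enal by two carbons and should give the E-disubstituted C9=C10 alkene.

Step 14
Reactants: 18 methyl 2-methyl-3-oxopentanoate
Product: 20 methyl 2,4-dimethyl-3,5-dioxoheptanoate, via sodium lithium dienolate 19 (not isolated)
Conditions: NaH, THF, 0 °C; n-BuLi, 0 °C; EtC(O)N(OMe)Me, −78 → 0 °C; aq. HCl
Reagents that add atoms: N-methoxy-N-methylpropanamide CCC(=O)N(C)OC
Why: γ-Acylation of the β-keto ester dianion by the N-methoxy-N-methylamide (Claisen-type condensation) gives the β,δ-diketo ester after collapse of the chelated tetrahedral intermediate on work-up.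

Step 15
Reactants: 20 methyl 2,4-dimethyl-3,5-dioxoheptanoate
Product: 21 6-ethyl-4-hydroxy-3,5-dimethyl-2H-pyran-2-one
Conditions: DBU, toluene, 60 °C
Reagents that add atoms: none
Why: DBU-promoted enolisation and lactonisation with loss of methanol closes the 4-hydroxy-2-pyrone.

Step 16
Reactants: 21 6-ethyl-4-hydroxy-3,5-dimethyl-2H-pyran-2-one
Product: 22 6-ethyl-2-methoxy-3,5-dimethyl-4H-pyran-4-one
Conditions: MeOTf, CH2Cl2, 25 °C; aq. NaHCO3
Reagents that add atoms: methyl trifluoromethanesulfonate COS(=O)(=O)C(F)(F)F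
Why: The hard methylating agent should alkylate the most basic oxygen, the lactone carbonyl, and loss of the hydroxyl proton then leaves the 2-methoxy-4-pyrone (regioselective O-methylation).

Step 17
Reactants: 17 (E,E)-dienal; 22 6-ethyl-2-methoxy-3,5-dimethyl-4H-pyran-4-one
Product: 24 aldol adduct (C11 carbinol; mixture of C11/C12 epimers), via lithiated pyrone 23 (not isolated)
Conditions: 22 (2.3 equiv), LiN(SiMe3)2 (2.3 equiv), THF, −78 °C; then 17, −78 °C, dark; aq. NH4Cl
Reagents that add atoms: none
Why: Deprotonation of the ethyl group, which is vinylogous to the pyrone carbonyl, and 1,2-addition of the anion to the aldehyde is an aldol reaction in which the extra equivalent of anion is consumed by the tertiary hydroxyl group and the new carbinol centres are erased in the next step.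

Step 18
Reactants: 24 aldol adduct
Product: 26 protected amaurone B (C3/C4 acetonide; 6β-OTBS; all-E tetraene), via C11 mesylate 25 (not isolated)
Conditions: MsCl, Et3N, CH2Cl2, 0 °C; then DBU, 25 °C, dark
Reagents that add atoms: none
Why: Mesylation of the secondary carbinol and DBU-induced E1cB elimination through the pyrone-stabilised anion should give the conjugated, thermodynamically preferred E alkene at C11=C12.

Step 19
Reactants: 26 protected amaurone B
Product: 27 4,6-bis-deacetyl amaurone B (C3, C4, C5, C6 tetrol)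
Conditions: aq. HCl (2 M), THF/MeOH, 0 → 25 °C, dark
Reagents that add atoms: none
Why: Acid-catalysed ketal hydrolysis and desilylation remove the acetonide and the C6 silyl ether in one operation without breaking any ring C–O bond.

Step 20
Reactants: 27 4,6-bis-deacetyl amaurone B
Product: 28 amaurone B
Conditions: Ac2O, pyridine, DMAP (cat.), CH2Cl2, 0 °C, dark
Reagents that add atoms: acetic anhydride CC(=O)OC(C)=O
Why: Acylation with Ac2O/pyridine should esterify the two secondary hydroxyl groups at C4 and C6, whereas the hindered tertiary hydroxyl groups at C3 and C5 do not react under these conditions.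

Compound list
1 | propiolic acid | C#CC(=O)O | starting material
2 | (E)-3-acetoxyacrylic acid | CC(=O)O/C=C/C(=O)O | intermediate
3 | oxazolidin-2-one | O=C1NCCO1 | starting material
4 | (E)-3-acetoxyacryloyl chloride | CC(=O)O/C=C/C(=O)Cl | intermediate
5 | 3-[(E)-3-acetoxyacryloyl]oxazolidin-2-one | CC(=O)O/C=C/C(=O)N1CCOC1=O | intermediate
6 | (E)-3-methylpenta-1,3-diene | C=C/C(C)=C/C | starting material
7 | 3-[(1R,2S,6R)-6-acetoxy-2,3-dimethylcyclohex-3-ene-1-carbonyl]oxazolidin-2-one (acyl cis to C2 methyl, trans to acetoxy) | O=C(N1CCOC1=O)[C@@H]2[C@H](C)C(C)=CC[C@H]2OC(C)=O | intermediate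
8 | (1R,5S,6S)-6-(hydroxymethyl)-4,5-dimethylcyclohex-3-en-1-ol | OC[C@@H]1[C@H](C)C(C)=CC[C@H]1O | intermediate
9 | bis-TBS ether of 8 (C7–OTBS, 6β-OTBS) | CC(C)(C)[Si](C)(C)OC[C@@H]1[C@H](C)C(C)=CC[C@H]1O[Si](C)(C)C(C)(C)C | intermediate
10 | C5 enone (C5=O conjugated with C3=C4; 1α-CH2OTBS, 2α-Me, 6β-OTBS) | CC(C)(C)[Si](C)(C)OC[C@@H]1[C@H](C)C(C)=CC(=O)[C@H]1O[Si](C)(C)C(C)(C)C | intermediate
11 | 3β,4β-dihydroxy ketone (3α-Me) | CC(C)(C)[Si](C)(C)OC[C@@H]1[C@H](C)[C@@](C)(O)[C@@H](O)C(=O)[C@H]1O[Si](C)(C)C(C)(C)C | intermediate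
12 | C3/C4 acetonide of 11 | CC(C)(C)[Si](C)(C)OC[C@@H]1[C@H](C)[C@@]2(C)OC(C)(C)O[C@H]2C(=O)[C@H]1O[Si](C)(C)C(C)(C)C | intermediate
13 | C5 tertiary alcohol (5α-Me, 5β-OH; acetonide; bis-TBS) | CC(C)(C)[Si](C)(C)OC[C@@H]1[C@H](C)[C@@]2(C)OC(C)(C)O[C@H]2[C@@](C)(O)[C@H]1O[Si](C)(C)C(C)(C)C | intermediate
14 | C7 primary alcohol (6β-OTBS, acetonide, 5β-OH) | OC[C@@H]1[C@H](C)[C@@]2(C)OC(C)(C)O[C@H]2[C@@](C)(O)[C@H]1O[Si](C)(C)C(C)(C)C | intermediate
15 | C7 aldehyde | O=C[C@@H]1[C@H](C)[C@@]2(C)OC(C)(C)O[C@H]2[C@@](C)(O)[C@H]1O[Si](C)(C)C(C)(C)C | intermediate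
16 | (E)-enal (ring–CH=C(Me)–CHO) | O=C/C(C)=C/[C@@H]1[C@H](C)[C@@]2(C)OC(C)(C)O[C@H]2[C@@](C)(O)[C@H]1O[Si](C)(C)C(C)(C)C | intermediate
17 | (E,E)-dienal (ring–CH=C(Me)–CH=CH–CHO) | O=C/C=C/C(C)=C/[C@@H]1[C@H](C)[C@@]2(C)OC(C)(C)O[C@H]2[C@@](C)(O)[C@H]1O[Si](C)(C)C(C)(C)C | intermediate
18 | methyl 2-methyl-3-oxopentanoate | CCC(=O)C(C)C(=O)OC | starting material
19 | sodium lithium dienolate of 18 | [Na+].[Li+].CC=C([O-])C(C)=C([O-])OC | intermediate
20 | methyl 2,4-dimethyl-3,5-dioxoheptanoate | CCC(=O)C(C)C(=O)C(C)C(=O)OC | intermediate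
21 | 6-ethyl-4-hydroxy-3,5-dimethyl-2H-pyran-2-one | CCc1oc(=O)c(C)c(O)c1C | intermediate
22 | 6-ethyl-2-methoxy-3,5-dimethyl-4H-pyran-4-one | CCc1oc(OC)c(C)c(=O)c1C | intermediate
23 | lithiated pyrone (anion at the ethyl CH of 22) | [Li+].C[CH-]c1oc(OC)c(C)c(=O)c1C | intermediate
24 | aldol adduct (C11 carbinol, C11/C12 epimer mixture) | COc1oc(C(C)C(O)/C=C/C(C)=C/[C@@H]2[C@H](C)[C@@]3(C)OC(C)(C)O[C@H]3[C@@](C)(O)[C@H]2O[Si](C)(C)C(C)(C)C)c(C)c(=O)c1C | intermediate
25 | C11 mesylate of 24 | COc1oc(C(C)C(OS(C)(=O)=O)/C=C/C(C)=C/[C@@H]2[C@H](C)[C@@]3(C)OC(C)(C)O[C@H]3[C@@](C)(O)[C@H]2O[Si](C)(C)C(C)(C)C)c(C)c(=O)c1C | intermediate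
26 | protected amaurone B (C3/C4 acetonide, 6β-OTBS, free 5β-OH) | COc1oc(/C(C)=C/C=C/C(C)=C/[C@@H]2[C@H](C)[C@@]3(C)OC(C)(C)O[C@H]3[C@@](C)(O)[C@H]2O[Si](C)(C)C(C)(C)C)c(C)c(=O)c1C | intermediate
27 | 4,6-bis-deacetyl amaurone B (tetrol) | COc1oc(/C(C)=C/C=C/C(C)=C/[C@@H]2[C@H](C)[C@@](C)(O)[C@@H](O)[C@@](C)(O)[C@H]2O)c(C)c(=O)c1C | intermediate
28 | amaurone B | COc1oc(/C(C)=C/C=C/C(C)=C/[C@@H]2[C@H](C)[C@@](C)(O)[C@@H](OC(C)=O)[C@@](C)(O)[C@H]2OC(C)=O)c(C)c(=O)c1C | target

Total step count: 20 (17 on the main line, 3 for the pyrone).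
Longest linear sequence: 17 steps (steps 1–13 and 17–20).

Steps most likely to fail

Step 3. The dienophile β-carbon may bond to the methyl-bearing diene terminus, steered by the internal methyl group, and face discrimination may weaken if the sluggish β-acetoxy imide has to be run warm. The fallback replaces catalyst control by auxiliary control under a stoichiometric aluminium Lewis acid at low temperature. It sets out from acid 2: chloride 4 is made as in step 2 and used to acylate lithiated (R)-4-benzyloxazolidin-2-one (n-BuLi, THF, −78 °C), giving 3-[(E)-3-acetoxyacryloyl]-(4R)-4-benzyloxazolidin-2-one F1. With Et2AlCl (1.4 equiv) and diene 6 in CH2Cl2 at −78 °C, the cationic aluminium chelate, whose benzyl group covers the Cα si face, should give the endo adduct 3-[(1R,2S,6R)-6-acetoxy-2,3-dimethylcyclohex-3-ene-1-carbonyl]-(4R)-4-benzyloxazolidin-2-one F2. The low temperature favours bonding next to the terminal methyl group, and minor isomers are now diastereomers that can be separated. LiBH4/MeOH in THF then removes auxiliary and acetate, and the route is rejoined at diol 8.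

Step 6. Hydrogen abstraction at C2 or at the C3 methyl group may compete with that at C5, and the oxidation may stall or over-oxidise. The fallback installs the C5 oxygen by alkene transposition instead of C–H oxidation and sets out from 9. Epoxidation (mCPBA, NaHCO3, CH2Cl2, 0 °C) gives the 3,4-epoxide F3, expected on the β face, although its configuration is immaterial. Opening at the secondary C4 with PhSeNa (from PhSeSePh and NaBH4, EtOH) gives the 3-hydroxy-4-phenylselanyl compound F4. Oxidation with H2O2/pyridine in THF gives the selenoxide F5, whose syn elimination can only run towards C5 because C3 is quaternary, and so gives the tertiary allylic alcohol F6 (3-hydroxy-3-methyl, C4=C5 alkene). Oxidative 1,3-transposition with [C5H5NH][CrO3Cl] in CH2Cl2 (Babler–Dauben oxidation) moves the oxygen to C5 and returns the route to enone 10.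

Step 18. The dienylic mesylate may ionise, with chloride capture or allylic transposition, and the C11=C12 geometry may erode during elimination. The fallback forms C11=C12 by direct olefination and replaces steps 17 and 18; it sets out from pyrone 22 and dienal 17. Anion 23 (LiN(SiMe3)2, 2 equiv, THF, −78 °C) is phosphorylated with ClP(O)(OEt)2 to give diethyl [1-(6-methoxy-3,5-dimethyl-4-oxo-4H-pyran-2-yl)ethyl]phosphonate F7. Deprotonation with NaH in THF gives the sodium salt of the phosphonate carbanion F8, used in excess to allow for the tertiary hydroxyl group of 17. Horner–Wadsworth–Emmons reaction of this pyrone-stabilised anion with 17 should give the E-trisubstituted alkene under thermodynamic control, and the route is rejoined at 26.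

Further compounds
F1 | step 3 | 3-[(E)-3-acetoxyacryloyl]-(4R)-4-benzyloxazolidin-2-one | CC(=O)O/C=C/C(=O)N1[C@H](Cc2ccccc2)COC1=O
F2 | step 3 | 3-[(1R,2S,6R)-6-acetoxy-2,3-dimethylcyclohex-3-ene-1-carbonyl]-(4R)-4-benzyloxazolidin-2-one | O=C(N1[C@H](Cc2ccccc2)COC1=O)[C@@H]3[C@H](C)C(C)=CC[C@H]3OC(C)=O
F3 | step 6 | 3β,4β-epoxide of 9 | CC(C)(C)[Si](C)(C)OC[C@@H]1[C@H](C)[C@@]2(C)O[C@H]2C[C@H]1O[Si](C)(C)C(C)(C)C
F4 | step 6 | 3β-hydroxy-4α-(phenylselanyl) compound | CC(C)(C)[Si](C)(C)OC[C@@H]1[C@H](C)[C@@](C)(O)[C@H]([Se]c2ccccc2)C[C@H]1O[Si](C)(C)C(C)(C)C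
F5 | step 6 | selenoxide of F4 | CC(C)(C)[Si](C)(C)OC[C@@H]1[C@H](C)[C@@](C)(O)[C@H]([Se](=O)c2ccccc2)C[C@H]1O[Si](C)(C)C(C)(C)C
F6 | step 6 | tertiary allylic alcohol (3β-OH, 3α-Me, C4=C5) | CC(C)(C)[Si](C)(C)OC[C@@H]1[C@H](C)[C@@](C)(O)C=C[C@H]1O[Si](C)(C)C(C)(C)C
F7 | step 18 | diethyl [1-(6-methoxy-3,5-dimethyl-4-oxo-4H-pyran-2-yl)ethyl]phosphonate | CCOP(=O)(OCC)C(C)c1oc(OC)c(C)c(=O)c1C
F8 | step 18 | sodium salt of the carbanion of F7 | [Na+].CCOP(=O)(OCC)[C-](C)c1oc(OC)c(C)c(=O)c1C
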